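(The numbers in the tables stem from a simulated flask on assumed constants; scatter was added.)

The X left over in larch, 30.6% at 2.00 h and 4.0% at 6.00 h, keeps falling although the charge of J less the E formed leaves 0.00560 M of J, so X reads as having a first-order way out that needs no J, with an apparent half-life of 1.36 h.

| setting | ash | cedar | larch | winter | dusk |
|---|---|---|---|---|---|
| X | 0.050 M (fed, over 40 min) | 0.050 M (fed, over 40 min) | 0.10 M (fed, over 40 min) | 0.050 M (fed, over 40 min) | 0.050 M |
| J | 0.063 M | 0.099 M | 0.045 M | 0.0450 M | 0.0450 M |
| remark | run made earlier | run made earlier | run made earlier |  | everything together at the start |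
| time |  |  |  | 30 h | 100 h |

| run | time / h | E / % | X / % |
|---|---|---|---|
| ash | 4.00 | 60.9 | 2.9 |
| ash | 8.00 | 63.5 | 0 |
| ash | 12.0 | 64.0 | 0.8 |
| ash | 15.0 | 63.5 | 1.0 |
| ash | 20.0 | 65.3 | 0 |
| ash | 25.0 | 63.7 | 0 |
| cedar | 2.00 | 68.9 | 7.4 |
| cedar | 3.00 | 73.5 | 1.4 |
| cedar | 5.00 | 75.4 | 1.2 |
| cedar | 8.00 | 75.9 | 0 |
| cedar | 15.0 | 76.1 | 0.8 |
| cedar | 25.0 | 76.4 | 0.7 |
| larch | 2.00 | 34.3 | 30.6 |
| larch | 4.00 | 37.4 | 11.4 |
| larch | 6.00 | 38.5 | 4.0 |
| larch | 12.0 | 39.4 | 0 |
| larch | 25.0 | 39.0 | 0.8 |

(scatter of a reading: 1 percentage point)

- a reading or a percentage of E counts all its forms, free or not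

* the flask that ends with the higher amount of E, in percent of the X charged, or "neither" when 2 percentage points or less lies between them (winter / dusk / neither)
* final E, as a percentage of the X charged, in winter
* final E, as a percentage of the X charged, in dusk

The ladder of times starts with the feed of 40 min, shorter than that half-life, so fed X should build up in the flask during the feed. The next rung is X itself, which ash reads at 0% by 8.00 h. Last comes the plateau, where E in ash stands flat to 25.0 h, and winter at 30 h and dusk at 100 h are read far behind the half-life. The number to watch in a repeat is therefore the height of the plateau, not its hour.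

That height is a contest between the loss of X and the route to E, which is pseudo-first-order in X at a given [J]. Counting one J per E, the charge of X equals E plus the crossing [J] times the logarithm of the ratio of first to last [J]. The ash plateau, 0.0320 M of E, gives 0.0254 M for the crossing [J], the concentration of J at which X goes to E as fast as to its first-order loss. Cedar reads 0.0246 M, but larch, whose [J] falls furthest, reads 0.0297 M, an excess this balance does not explain.

Winter starts above the crossing, so E leads at first. A trial E of 0.0270 M uses 0.0503 M of X, slightly over the charge, and one Newton step gives 0.0269 M, or 53.8%. The last [J] of this balance is 0.0181 M, below the crossing, so control changes hands during winter. The balance holds no term in [X], so this reckoning gives dusk the same figure.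

The forecast says 53.5% for winter, 52.5% for dusk, and neither. It too holds that “dumping X in at once changes nothing”, but it differs from the reckoning here by taking about a point off dusk for a possible second-order loss.

The simulation gives 53.3% in winter and 53.3% in dusk, so the answer is neither.

    X + J → E (k = 15.3 L mol⁻¹ h⁻¹)
    X → D (k = 0.389 h⁻¹)
    J + D → Z (k = 2.07 L mol⁻¹ h⁻¹)
    D ⇌ G (K = 3.10, k = 0.772 h⁻¹)
    L ⇌ E, rate k5*(cs5 - [E]) while solid is left; crystals form when [E] > cs5 (solubility = 40.0 mM, k = 2.21 h⁻¹)

A neighbour of winter charged with 0.11 M of J, 2.20 equiv, goes through the same balance with the crossing [J] of 0.0254 M, which puts its E at 77.8% of the X charged. The simulated neighbour ends at 77.7%. At 30.0 h its J stands at 58% of its charge, which is 0.0641 M, above the crossing, while J in winter stands at 29.2% of its own charge.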